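**Strategy**

The O1–C2–C3–C3a–C7a dihydrofuran ring of the dihydrobenzofuran that carries the cis-stilbene is obtained by contracting the pyranone ring of the chiral-pool flavanone (2S)-naringenin. Its C2 stereocentre, 4-hydroxyphenyl group and phloroglucinol ring A map onto C2, its aryl group and the resorcinol ring. A hypervalent-iodine 1,2-aryl shift moves C4a from C4 to C3, turns the ketone carbon into an exocyclic ester and sets C3 trans to C2. That ester is then replaced, with decarboxylation, by the second dihydrobenzofuran (from a rhodium-carbene C–H insertion). The former 5-OH, kept as a triflate, takes up the alkyne that becomes the Z-alkene.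

Key step: step 3

Assumption: (2S)-naringenin is used as the commercial, enantiomerically enriched natural flavanone; its enantiomeric purity is to be checked by chiral HPLC and, if needed, raised by preparative chiral chromatography at the stage of 2.
Assumption: the R enantiomer of the rhodium catalyst in step 10 is taken to give the (3R) series; should the sense of induction be opposite on this substrate, the S enantiomer of the catalyst is used instead.

**Route**

Step 1
Reactants: 1 (2S)-naringenin
Product: 2 (2S)-5-hydroxy-7-methoxy-2-(4-methoxyphenyl)-2,3-dihydro-4H-chromen-4-one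
Conditions: CH2N2 (excess), Et2O/MeOH, 0 °C to rt
Reagents that add atoms: diazomethane C=[N+]=[N-]
Why: Diazomethane O-methylates the two acidic, non-chelated phenols (7-OH and 4'-OH) under neutral conditions, so the base-labile C2 stereocentre is not racemised through chalcone formation, while the 5-OH hydrogen-bonded to the C4 carbonyl stays free (chemoselective phenol methylation).

Step 2
Reactants: 2 (2S)-5-hydroxy-7-methoxy-2-(4-methoxyphenyl)-2,3-dihydro-4H-chromen-4-one
Product: 3 (2S)-7-methoxy-2-(4-methoxyphenyl)-4-oxo-3,4-dihydro-2H-chromen-5-yl trifluoromethanesulfonate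
Conditions: Tf2O, pyridine, CH2Cl2, −20 to 0 °C
Reagents that add atoms: trifluoromethanesulfonic anhydride O=S(=O)(OS(=O)(=O)C(F)(F)F)C(F)(F)F
Why: The chelated 5-OH is sulfonylated by Tf2O with pyridine as a mild base (aryl triflate formation), which masks the phenol for the acidic oxidation and installs the handle for the later cross-coupling without touching C2.

Step 3
Reactants: 3 (2S)-7-methoxy-2-(4-methoxyphenyl)-4-oxo-3,4-dihydro-2H-chromen-5-yl trifluoromethanesulfonate
Product: 5 methyl (2S,3S)-6-methoxy-2-(4-methoxyphenyl)-4-(trifluoromethanesulfonyloxy)-2,3-dihydro-1-benzofuran-3-carboxylate (2,3-trans), via methyl enol ether 4 (not isolated)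
Conditions: PhI(OAc)2, conc. H2SO4, HC(OMe)3, rt; aqueous work-up
Reagents that add atoms: trimethyl orthoformate COC(OC)OC; water O
Why: In acidic trimethyl orthoformate the ketone of 3 is converted into methyl enol ether 4, which is attacked at C3 by the electrophilic trivalent iodine of PhI(OAc)2 on the face anti to the C2 aryl group while methanol adds to C4; the electron-rich ring-A carbon C4a (para to the 7-OMe group) then migrates from C4 to C3 with expulsion of iodobenzene, leaving a dimethoxycarbenium ion at the now exocyclic C4 that is hydrolysed to the methyl ester on work-up. The reaction type is the known hypervalent-iodine oxidative 1,2-aryl shift (ring contraction) of flavanones to methyl trans-2-aryl-2,3-dihydrobenzofuran-3-carboxylates. The five-membered O1–C2–C3–C3a–C7a ring is closed by contraction of the six-membered pyranone ring, the C3–C3a bond forming through a bridged phenonium-type (3-exo) transition state as C4 leaves the ring. C2 is untouched and keeps the S configuration of naringenin; the new C3 stereocentre is set trans to the C2 aryl group because the iodane enters anti to that group and is displaced with inversion by the ring bond antiperiplanar to it, and because the epimerisable ester settles in the trans arrangement under the acidic conditions. The step needs migration of C4a to win over the 2→3 shift of the anisyl ring and over elimination to the flavone: the equatorial trans C3–I bond is antiperiplanar to C4–C4a and not to the C2–aryl bond, the 7-OMe group raises the migratory aptitude of ring A, and ketalisation in orthoformate makes C4 a stabilised carbenium terminus. The triflate and both aryl methyl ethers are inert to the acid and to the oxidant.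

Step 4
Reactants: 5 methyl (2S,3S)-6-methoxy-2-(4-methoxyphenyl)-4-(trifluoromethanesulfonyloxy)-2,3-dihydro-1-benzofuran-3-carboxylate
Product: 6 (2S,3S)-6-methoxy-2-(4-methoxyphenyl)-4-(trifluoromethanesulfonyloxy)-2,3-dihydro-1-benzofuran-3-carboxylic acid
Conditions: Me3SnOH, ClCH2CH2Cl, 80 °C; then cold 1 M HCl wash
Reagents that add atoms: trimethyltin hydroxide C[Sn](C)(C)O
Why: Me3SnOH cleaves the hindered methyl ester through a neutral tin carboxylate without forming an ester enolate, so C3 does not epimerise, the dihydrofuran does not open by beta-elimination of the phenoxide, and the aryl triflate stays intact (mild ester hydrolysis).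

Step 5
Reactants: 6 (2S,3S)-6-methoxy-2-(4-methoxyphenyl)-4-(trifluoromethanesulfonyloxy)-2,3-dihydro-1-benzofuran-3-carboxylic acid
Product: 7 1,3-dioxoisoindolin-2-yl (2S,3S)-6-methoxy-2-(4-methoxyphenyl)-4-(trifluoromethanesulfonyloxy)-2,3-dihydro-1-benzofuran-3-carboxylate
Conditions: N-hydroxyphthalimide, N,N'-diisopropylcarbodiimide, DMAP (5 mol%), CH2Cl2, 0 °C to rt; used without long storage
Reagents that add atoms: N-hydroxyphthalimide O=C1c2ccccc2C(=O)N1O
Why: Carbodiimide coupling (Steglich-type esterification) gives the redox-active ester under nearly neutral conditions at low temperature, which limits enolisation of the activated ester, and no stereocentre is touched.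

Step 6
Reactants: 8 2-hydroxy-5-iodo-3-methoxybenzaldehyde; 9 4-methoxybenzyl chloride
Product: 10 5-iodo-3-methoxy-2-[(4-methoxyphenyl)methoxy]benzaldehyde
Conditions: K2CO3, DMF, 60 °C
Reagents that add atoms: none
Why: Williamson ether synthesis on the acidic ortho-formyl phenol; the benzylic CH2 introduced here becomes C2 of the second dihydrobenzofuran.

Step 7
Reactants: 10 5-iodo-3-methoxy-2-[(4-methoxyphenyl)methoxy]benzaldehyde; 11 3,5-dimethoxyphenylmagnesium chloride (THF solution)
Product: 12 (3,5-dimethoxyphenyl){5-iodo-3-methoxy-2-[(4-methoxyphenyl)methoxy]phenyl}methanol (racemic)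
Conditions: THF, −78 to 0 °C; aq. NH4Cl
Reagents that add atoms: none
Why: Grignard addition to the aldehyde at low temperature, where iodine–magnesium exchange of the electron-rich aryl iodide is slow; the carbinol stereocentre is of no consequence because it is oxidised in step 8.

Step 8
Reactants: 12 (3,5-dimethoxyphenyl){5-iodo-3-methoxy-2-[(4-methoxyphenyl)methoxy]phenyl}methanol
Product: 13 (3,5-dimethoxyphenyl){5-iodo-3-methoxy-2-[(4-methoxyphenyl)methoxy]phenyl}methanone
Conditions: activated MnO2 (excess), CH2Cl2, rt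
Reagents that add atoms: none
Why: Activated MnO2 oxidises the doubly benzylic alcohol to the benzophenone without touching the aryl iodide or the ethers (benzylic alcohol oxidation).

Step 9
Reactants: 13 (3,5-dimethoxyphenyl){5-iodo-3-methoxy-2-[(4-methoxyphenyl)methoxy]phenyl}methanone
Product: 14 the N-unsubstituted hydrazone of ketone 13 (E/Z mixture)
Conditions: N2H4·H2O (excess), AcOH (cat.), EtOH, 80 °C
Reagents that add atoms: hydrazine NN
Why: Condensation of the diaryl ketone with excess hydrazine gives the free hydrazone (hydrazone formation), the precursor of the donor/donor diazo compound.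

Step 10
Reactants: 14 hydrazone of ketone 13
Product: 16 (2S,3R)-3-(3,5-dimethoxyphenyl)-5-iodo-7-methoxy-2-(4-methoxyphenyl)-2,3-dihydro-1-benzofuran (2,3-cis), via diaryldiazomethane 15 (not isolated)
Conditions: MnO2, CH2Cl2, 0 °C, filtration; then Rh2(R-PTAD)4 (dirhodium tetrakis[(R)-N-phthaloyl-(1-adamantyl)glycinate], 1 mol%), CH2Cl2, 0 °C
Reagents that add atoms: none
Why: MnO2 dehydrogenates the hydrazone to diaryldiazomethane 15, whose rhodium carbene inserts into the activated benzylic C–H bond of the adjacent 4-methoxybenzyl ether through a five-membered transition state (enantioselective intramolecular C–H insertion of a donor/donor carbene), the chiral carboxylate ligands fixing C3 as R and the concerted insertion giving the kinetic 2,3-cis product with C2 as S.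

Step 11
Reactants: 16 (2S,3R)-3-(3,5-dimethoxyphenyl)-5-iodo-7-methoxy-2-(4-methoxyphenyl)-2,3-dihydro-1-benzofuran
Product: 17 (2R,3R)-3-(3,5-dimethoxyphenyl)-5-iodo-7-methoxy-2-(4-methoxyphenyl)-2,3-dihydro-1-benzofuran (2,3-trans)
Conditions: CF3CO2H, CH2Cl2 (dilute), 0 °C to rt
Reagents that add atoms: none
Why: Acid ionises the C2–O bond to a 4-methoxybenzyl cation tethered to the phenol, and reclosure delivers the thermodynamically favoured 2,3-trans isomer, inverting C2 to R while the non-ionisable C3 stays R (acid-mediated epimerisation).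

Step 12
Reactants: 7 1,3-dioxoisoindolin-2-yl (2S,3S)-6-methoxy-2-(4-methoxyphenyl)-4-(trifluoromethanesulfonyloxy)-2,3-dihydro-1-benzofuran-3-carboxylate; 17 (2R,3R)-3-(3,5-dimethoxyphenyl)-5-iodo-7-methoxy-2-(4-methoxyphenyl)-2,3-dihydro-1-benzofuran
Product: 18 (2S,3S)-3-[(2R,3R)-3-(3,5-dimethoxyphenyl)-7-methoxy-2-(4-methoxyphenyl)-2,3-dihydro-1-benzofuran-5-yl]-6-methoxy-2-(4-methoxyphenyl)-2,3-dihydro-1-benzofuran-4-yl trifluoromethanesulfonate
Conditions: NiBr2(dme) (20 mol%), 4,4'-di-tert-butyl-2,2'-bipyridine (20 mol%), Zn dust, DMA, rt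
Reagents that add atoms: none
Why: Nickel-catalysed decarboxylative cross-electrophile coupling: single-electron reduction of the N-acyloxyphthalimide releases CO2 and the benzylic C3 radical, which is captured by the arylnickel species formed from iodide 17 and reductively eliminated on the face anti to the C2 aryl group, so C3 is reset as S (2,3-trans) under substrate control while the bipyridine–nickel catalyst leaves the aryl triflate untouched.

Step 13
Reactants: 18 the coupled aryl triflate; 19 1-ethynyl-4-methoxybenzene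
Product: 20 (2S,3S)-3-[(2R,3R)-3-(3,5-dimethoxyphenyl)-7-methoxy-2-(4-methoxyphenyl)-2,3-dihydro-1-benzofuran-5-yl]-6-methoxy-2-(4-methoxyphenyl)-4-[(4-methoxyphenyl)ethynyl]-2,3-dihydro-1-benzofuran
Conditions: Pd(PPh3)4 (10 mol%), CuI (10 mol%), n-Bu4NI, Et3N, DMF, 70 °C
Reagents that add atoms: none
Why: Sonogashira coupling of the aryl triflate with the terminal alkyne installs the two stilbene carbons and the last aryl ring; no stereocentre is affected and the methyl ethers are inert.

Step 14
Reactants: 20 the heptamethyl ether alkyne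
Product: 21 (2S,3S)-3-[(2R,3R)-3-(3,5-dihydroxyphenyl)-7-hydroxy-2-(4-hydroxyphenyl)-2,3-dihydro-1-benzofuran-5-yl]-2-(4-hydroxyphenyl)-4-[(4-hydroxyphenyl)ethynyl]-2,3-dihydro-1-benzofuran-6-ol
Conditions: BBr3 (excess), CH2Cl2, −78 to 0 °C; MeOH, then aq. NaHCO3
Reagents that add atoms: none
Why: BBr3 cleaves all seven aryl methyl ethers by bromide attack on the boron-activated methyl groups (Lewis-acid O-demethylation), the alkyne being inert where a stilbene would cyclise, and any transient ionisation of the benzylic C2–O bonds recloses to the favoured trans rings because C3 and C3' cannot ionise.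

Step 15
Reactants: 21 the heptaphenol alkyne
Product: 22 (2S,3S)-3-[(2R,3R)-3-(3,5-dihydroxyphenyl)-7-hydroxy-2-(4-hydroxyphenyl)-2,3-dihydro-1-benzofuran-5-yl]-2-(4-hydroxyphenyl)-4-[(Z)-2-(4-hydroxyphenyl)ethenyl]-2,3-dihydro-1-benzofuran-6-ol (target)
Conditions: H2 (1 atm), Pd/CaCO3 poisoned with Pb(OAc)2 (Lindlar catalyst), quinoline, EtOAc/MeOH, rt, in the dark, stopped after one equivalent of H2
Reagents that add atoms: none
Why: Lindlar semihydrogenation adds one equivalent of H2 in a syn fashion on the poisoned palladium surface, giving the Z-alkene, and tolerates the free phenols and the benzylic ethers.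

**Compound list**

1 | (2S)-naringenin | O=C1C[C@@H](c2ccc(O)cc2)Oc2cc(O)cc(O)c12 | starting material
2 | (2S)-5-hydroxy-7-methoxy-2-(4-methoxyphenyl)-2,3-dihydro-4H-chromen-4-one | O=C1C[C@@H](c2ccc(OC)cc2)Oc2cc(OC)cc(O)c12 | intermediate
3 | (2S)-7-methoxy-2-(4-methoxyphenyl)-4-oxo-3,4-dihydro-2H-chromen-5-yl trifluoromethanesulfonate | O=C1C[C@@H](c2ccc(OC)cc2)Oc2cc(OC)cc(OS(=O)(=O)C(F)(F)F)c12 | intermediate
4 | (2S)-4,7-dimethoxy-2-(4-methoxyphenyl)-2H-chromen-5-yl trifluoromethanesulfonate (methyl enol ether, not isolated) | COC1=C[C@@H](c2ccc(OC)cc2)Oc2cc(OC)cc(OS(=O)(=O)C(F)(F)F)c12 | intermediate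
5 | methyl (2S,3S)-6-methoxy-2-(4-methoxyphenyl)-4-(trifluoromethanesulfonyloxy)-2,3-dihydro-1-benzofuran-3-carboxylate | FC(F)(F)S(=O)(=O)Oc1cc(OC)cc2c1[C@H](C(=O)OC)[C@@H](c1ccc(OC)cc1)O2 | intermediate
6 | (2S,3S)-6-methoxy-2-(4-methoxyphenyl)-4-(trifluoromethanesulfonyloxy)-2,3-dihydro-1-benzofuran-3-carboxylic acid | FC(F)(F)S(=O)(=O)Oc1cc(OC)cc2c1[C@H](C(=O)O)[C@@H](c1ccc(OC)cc1)O2 | intermediate
7 | 1,3-dioxoisoindolin-2-yl (2S,3S)-6-methoxy-2-(4-methoxyphenyl)-4-(trifluoromethanesulfonyloxy)-2,3-dihydro-1-benzofuran-3-carboxylate | FC(F)(F)S(=O)(=O)Oc1cc(OC)cc2c1[C@H](C(=O)ON1C(=O)c3ccccc3C1=O)[C@@H](c1ccc(OC)cc1)O2 | intermediate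
8 | 2-hydroxy-5-iodo-3-methoxybenzaldehyde | O=Cc1cc(I)cc(OC)c1O | starting material
9 | 4-methoxybenzyl chloride | COc1ccc(CCl)cc1 | starting material
10 | 5-iodo-3-methoxy-2-[(4-methoxyphenyl)methoxy]benzaldehyde | O=Cc1cc(I)cc(OC)c1OCc1ccc(OC)cc1 | intermediate
11 | 3,5-dimethoxyphenylmagnesium chloride | COc1cc(OC)cc([Mg]Cl)c1 | starting material
12 | (3,5-dimethoxyphenyl){5-iodo-3-methoxy-2-[(4-methoxyphenyl)methoxy]phenyl}methanol (racemic) | OC(c1cc(OC)cc(OC)c1)c1cc(I)cc(OC)c1OCc1ccc(OC)cc1 | intermediate
13 | (3,5-dimethoxyphenyl){5-iodo-3-methoxy-2-[(4-methoxyphenyl)methoxy]phenyl}methanone | O=C(c1cc(OC)cc(OC)c1)c1cc(I)cc(OC)c1OCc1ccc(OC)cc1 | intermediate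
14 | hydrazone of ketone 13 | NN=C(c1cc(OC)cc(OC)c1)c1cc(I)cc(OC)c1OCc1ccc(OC)cc1 | intermediate
15 | (3,5-dimethoxyphenyl){5-iodo-3-methoxy-2-[(4-methoxyphenyl)methoxy]phenyl}diazomethane (not isolated) | [N-]=[N+]=C(c1cc(OC)cc(OC)c1)c1cc(I)cc(OC)c1OCc1ccc(OC)cc1 | intermediate
16 | (2S,3R)-3-(3,5-dimethoxyphenyl)-5-iodo-7-methoxy-2-(4-methoxyphenyl)-2,3-dihydro-1-benzofuran (cis) | Ic1cc(OC)c2c(c1)[C@@H](c1cc(OC)cc(OC)c1)[C@@H](c1ccc(OC)cc1)O2 | intermediate
17 | (2R,3R)-3-(3,5-dimethoxyphenyl)-5-iodo-7-methoxy-2-(4-methoxyphenyl)-2,3-dihydro-1-benzofuran (trans) | Ic1cc(OC)c2c(c1)[C@@H](c1cc(OC)cc(OC)c1)[C@H](c1ccc(OC)cc1)O2 | intermediate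
18 | (2S,3S)-3-[(2R,3R)-3-(3,5-dimethoxyphenyl)-7-methoxy-2-(4-methoxyphenyl)-2,3-dihydro-1-benzofuran-5-yl]-6-methoxy-2-(4-methoxyphenyl)-2,3-dihydro-1-benzofuran-4-yl trifluoromethanesulfonate | FC(F)(F)S(=O)(=O)Oc1cc(OC)cc2c1[C@H](c1cc(OC)c3c(c1)[C@@H](c1cc(OC)cc(OC)c1)[C@H](c1ccc(OC)cc1)O3)[C@@H](c1ccc(OC)cc1)O2 | intermediate
19 | 1-ethynyl-4-methoxybenzene | COc1ccc(C#C)cc1 | starting material
20 | heptamethyl ether alkyne (4-[(4-methoxyphenyl)ethynyl] analogue of 18) | COc1ccc(C#Cc2cc(OC)cc3c2[C@H](c2cc(OC)c4c(c2)[C@@H](c2cc(OC)cc(OC)c2)[C@H](c2ccc(OC)cc2)O4)[C@@H](c2ccc(OC)cc2)O3)cc1 | intermediate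
21 | heptaphenol alkyne | Oc1ccc(C#Cc2cc(O)cc3c2[C@H](c2cc(O)c4c(c2)[C@@H](c2cc(O)cc(O)c2)[C@H](c2ccc(O)cc2)O4)[C@@H](c2ccc(O)cc2)O3)cc1 | intermediate
22 | CNP0172909.2 | Oc1ccc(/C=C\c2cc(O)cc3c2[C@H](c2cc(O)c4c(c2)[C@@H](c2cc(O)cc(O)c2)[C@H](c2ccc(O)cc2)O4)[C@@H](c2ccc(O)cc2)O3)cc1 | target

**Totals**

Total step count: 15.
Longest linear sequence: 10 steps (from 8 through steps 6–11 and 12–15); the naringenin branch is 9 steps.

**Steps most likely to fail**

Step 3 (key ring contraction). What may go wrong: migration of ring A is outrun by the 2→3 shift of the anisyl ring or by dehydrogenation of the heterocycle, or the strong acid ionises the C2–O bond and erodes the enantiomeric purity. The fallback sets out from 3 and returns at 5; it keeps the ring contraction but runs it as a Wolff rearrangement. Compound 3 is deprotonated with LiHMDS in THF at −78 °C, where beta-elimination of the enolate is slow, and acylated with 2,2,2-trifluoroethyl trifluoroacetate to the 3-trifluoroacetyl flavanone F1. Detrifluoroacetylative diazo transfer with MsN3 and Et3N in MeCN/H2O then gives the 3-diazo flavanone F2. Irradiation at 350 nm in MeOH expels N2, ring carbon C4a migrates to the carbene carbon, and methanol adds to the resulting ketene. This gives 5 together with its 2,3-cis epimer F3, which is equilibrated to 5 with catalytic NaOMe in MeOH.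

Step 12 (decarboxylative arylation). What may go wrong: dimerisation or reduction of the stabilised benzylic C3 radical before it meets the arylnickel species, beta-hydride loss from the alkylnickel intermediate with aromatisation of the dihydrofuran, reduction of the aryl iodide, or attack of the catalyst on the triflate. The fallback sets out from 17 and 7 and returns at 18; it replaces the cross-electrophile mode by coupling with a preformed aryl nucleophile and no external reductant. Iodide 17 is converted by direct zinc insertion (Zn dust, LiCl, THF, 50 °C) into the arylzinc iodide F4. F4 is then coupled with redox-active ester 7 under NiCl2(dme)/4,4'-di-tert-butyl-2,2'-bipyridine in THF/DMF at rt (decarboxylative Negishi-type arylation), again with aryl delivery anti to the C2 aryl group, to give 18.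

Step 13 (Sonogashira coupling). What may go wrong: slow oxidative addition into the electron-rich C4–OTf bond, which is flanked by the C3 centre now carrying two bulky groups, so that S–O cleavage of the triflate and oxidative dimerisation of the alkyne take over. The fallback sets out from 5 and returns at 20; it moves the alkynylation forward to the stage where C3 carries only the ester. Ester 5 is coupled with 19 (Pd(PPh3)4, CuI, Et3N, DMF) to the alkynyl ester F5, which is cleaved with Me3SnOH to the alkynyl acid F6. F6 is converted with N-hydroxyphthalimide and N,N'-diisopropylcarbodiimide into the alkynyl redox-active ester F7. F7 is then joined to iodide 17 under the nickel conditions of step 12 to give 20 directly.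

**Further compounds**

F1 | step 3 | (2S)-7-methoxy-2-(4-methoxyphenyl)-4-oxo-3-(trifluoroacetyl)-3,4-dihydro-2H-chromen-5-yl trifluoromethanesulfonate (C3 epimers and enol form) | O=C1C(C(=O)C(F)(F)F)[C@@H](c2ccc(OC)cc2)Oc2cc(OC)cc(OS(=O)(=O)C(F)(F)F)c12
F2 | step 3 | (2R)-3-diazo-7-methoxy-2-(4-methoxyphenyl)-4-oxo-3,4-dihydro-2H-chromen-5-yl trifluoromethanesulfonate (same spatial arrangement at C2 as in 3; only the descriptor changes) | O=C1C(=[N+]=[N-])[C@@H](c2ccc(OC)cc2)Oc2cc(OC)cc(OS(=O)(=O)C(F)(F)F)c12
F3 | step 3 | methyl (2S,3R)-6-methoxy-2-(4-methoxyphenyl)-4-(trifluoromethanesulfonyloxy)-2,3-dihydro-1-benzofuran-3-carboxylate (2,3-cis) | FC(F)(F)S(=O)(=O)Oc1cc(OC)cc2c1[C@@H](C(=O)OC)[C@@H](c1ccc(OC)cc1)O2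
F4 | step 12 | [(2R,3R)-3-(3,5-dimethoxyphenyl)-7-methoxy-2-(4-methoxyphenyl)-2,3-dihydro-1-benzofuran-5-yl]zinc iodide | I[Zn]c1cc(OC)c2c(c1)[C@@H](c1cc(OC)cc(OC)c1)[C@H](c1ccc(OC)cc1)O2
F5 | step 13 | methyl (2S,3S)-6-methoxy-2-(4-methoxyphenyl)-4-[(4-methoxyphenyl)ethynyl]-2,3-dihydro-1-benzofuran-3-carboxylate | COc1ccc(C#Cc2cc(OC)cc3c2[C@H](C(=O)OC)[C@@H](c2ccc(OC)cc2)O3)cc1
F6 | step 13 | (2S,3S)-6-methoxy-2-(4-methoxyphenyl)-4-[(4-methoxyphenyl)ethynyl]-2,3-dihydro-1-benzofuran-3-carboxylic acid | COc1ccc(C#Cc2cc(OC)cc3c2[C@H](C(=O)O)[C@@H](c2ccc(OC)cc2)O3)cc1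
F7 | step 13 | 1,3-dioxoisoindolin-2-yl (2S,3S)-6-methoxy-2-(4-methoxyphenyl)-4-[(4-methoxyphenyl)ethynyl]-2,3-dihydro-1-benzofuran-3-carboxylate | COc1ccc(C#Cc2cc(OC)cc3c2[C@H](C(=O)ON2C(=O)c4ccccc4C2=O)[C@@H](c2ccc(OC)cc2)O3)cc1
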